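**Strategy**

- **Cuts:** O1–C2 of ring C is cut first. Ring D is then taken back through its C5'–vinyl bond to a C4' 1,1-dimethylpropargyl ether. Ring B is cut at C2'–C3' and C1'–C6'. Last come the C2–alkyne bond and the propargyl–prenyl bond.
- **Enabling feature:** ring B carries C1' (benzylic carbon), C2' (prenyl), C3' (OH) and C4' (ether O) in a row, and its single hydrogen at C6' stands para to the C3' hydroxyl. This is the pattern left when the oxygen bridge of a 3-alkoxyfuran/ynone cycloadduct opens, so the furan oxygen ends up as the C3' hydroxyl.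
- **Forward order:** umbelliferone supplies ring A and C2–C4 after its lactone is opened to a Weinreb amide, and a prenyl acetylide turns the amide into the ynone. Ring B is built by furan Diels–Alder reaction and aromatisation, ring D by a propargyl Claisen cascade at C5', and ring C last by a Mitsunobu closure.
- **Stereochemistry:** C2 is the only stereocentre. Catalyst-controlled asymmetric transfer hydrogenation sets it as the (R)-carbinol, and the SN2 ring closure inverts it to (S).
- **Protecting groups:** the ring A phenol that becomes O1 travels as an allyl ether from the amide to the carbinol, so the ynone, the cycloaddition and the catechol alkylation meet no competing phenol. O7 is a triisopropylsilyl ether, and the furan oxygen carries a 4-methoxybenzyl group.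

Key step: step 8

Remark: flavan numbering is used (O1, C2–C4, ring A C4a–C8a, ring B C1'–C6', ring D the dimethylpyran). The given SMILES encodes the 2S configuration (O1 > C1' > C3 > H).

Step 1
Reactants: 1 umbelliferone (7-hydroxy-2H-chromen-2-one)
Product: 2 7-hydroxychroman-2-one
Conditions: H2 (3 atm), 10% Pd/C, AcOH, 50 °C
Reagents that add atoms: none
Why: Heterogeneous catalytic hydrogenation saturates the electron-poor C3=C4 bond of the coumarin long before the arene or the lactone carbonyl is touched.

Step 2
Reactants: 2 7-hydroxychroman-2-one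
Product: 3 7-(triisopropylsilyloxy)chroman-2-one
Conditions: TIPSCl, imidazole, DMF, rt
Reagents that add atoms: triisopropylsilyl chloride, CC(C)[Si](Cl)(C(C)C)C(C)C
Why: Standard silyl ether formation at the only hydroxyl group, with the bulky silyl group chosen because it must outlast organolithium, dilute acid, amidine base, heat and amine before fluoride removes it in the last step.

Step 3
Reactants: 3 7-(triisopropylsilyloxy)chroman-2-one
Product: 4 3-[2-hydroxy-4-(triisopropylsilyloxy)phenyl]-N-methoxy-N-methylpropanamide
Conditions: MeNH(OMe)·HCl, i-PrMgCl, THF, −20 to 0 °C; aq NH4Cl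
Reagents that add atoms: N,O-dimethylhydroxylamine hydrochloride, CNOC.Cl
Why: Weinreb amide formation by aminolysis of the activated aryl ester with the magnesium amide, which opens the lactone and releases the phenol that will become O1.

Step 4
Reactants: 4 3-[2-hydroxy-4-(triisopropylsilyloxy)phenyl]-N-methoxy-N-methylpropanamide
Product: 5 3-[2-allyloxy-4-(triisopropylsilyloxy)phenyl]-N-methoxy-N-methylpropanamide
Conditions: allyl bromide, K2CO3, acetone, 50 °C
Reagents that add atoms: allyl bromide, C=CCBr
Why: Williamson ether synthesis at the only acidic site, giving an ether that stops the phenol from consuming acetylide, forming a hemiketal, adding to the ynone or competing in step 10, and that zerovalent palladium later removes under neutral conditions.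

Step 5
Reactants: 6 prenyl bromide (1-bromo-3-methylbut-2-ene), 7 ethynylmagnesium bromide
Product: 8 5-methylhex-4-en-1-yne
Conditions: 7 (1.5 equiv), CuCl (5 mol %), THF, 0 °C to rt; distillation
Reagents that add atoms: none
Why: Copper-catalysed allylic substitution by an alkynyl Grignard reagent, which with a prenyl halide takes place at the unhindered primary carbon (SN2) to give the skipped enyne, the excess of 7 suppressing double alkylation.

Step 6
Reactants: 8 5-methylhex-4-en-1-yne, 5 3-[2-allyloxy-4-(triisopropylsilyloxy)phenyl]-N-methoxy-N-methylpropanamide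
Product: 10 1-[2-allyloxy-4-(triisopropylsilyloxy)phenyl]-8-methylnon-7-en-4-yn-3-one, via lithium acetylide 9 (not isolated)
Conditions: 8, n-BuLi, THF, −78 °C; then 5, −78 to −20 °C; inverse quench into cold 0.5 M HCl/Et2O
Reagents that add atoms: none
Why: Weinreb ketone synthesis, in which the chelated tetrahedral adduct persists until the quench so that only one acetylide adds, while pouring into cold dilute acid keeps the released N,O-dimethylhydroxylamine protonated and denies any base access to the doubly activated CH2 between alkyne and alkene.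

Step 7
Reactants: 11 3-bromofuran
Product: 12 3-(4-methoxybenzyloxy)furan
Conditions: 4-methoxybenzyl alcohol, CuI (10 mol %), 3,4,7,8-tetramethyl-1,10-phenanthroline (20 mol %), Cs2CO3, toluene, 110 °C, sealed tube
Reagents that add atoms: 4-methoxybenzyl alcohol, COc1ccc(CO)cc1
Why: Ullmann-type copper-catalysed C–O coupling of a heteroaryl bromide with a primary benzylic alcohol, the ligand-accelerated form of the classical alkoxylation of 3-bromofuran.

Step 8
Reactants: 10 1-[2-allyloxy-4-(triisopropylsilyloxy)phenyl]-8-methylnon-7-en-4-yn-3-one, 12 3-(4-methoxybenzyloxy)furan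
Product: 14 1-[3-hydroxy-4-(4-methoxybenzyloxy)-2-prenylphenyl]-3-[2-allyloxy-4-(triisopropylsilyloxy)phenyl]propan-1-one, via oxanorbornadiene cycloadduct 13 (not isolated)
Conditions: 12 (3 equiv), dry toluene (2 M in 10), BHT (cat.), 100 °C, sealed tube; then PPTS (5 mol %), CH2Cl2, rt
Reagents that add atoms: none
Why: Proposed new method: the alkoxy group raises the HOMO of furan 12 and places its largest coefficient at C2, the ketone places the largest LUMO coefficient of ynone 10 at the prenyl-bearing β-carbon, and a concerted but asynchronous suprafacial [4+2] cycloaddition should therefore join furan C2 to Cβ (C3'–C2') slightly ahead of furan C5 to Cα (C6'–C1'), closing the six-membered carbocycle of ring B in an intermolecular cycloaddition as the oxygen-bridged bicycle 13. In 13 the enol ether oxygen on C4' pushes through C4'=C5' and expels the bridge oxygen from the allylic bridgehead C6'; the cation so formed carries its charge on C4', C6' and C2' but not on the acyl-bearing C1', and loss of the C3' proton then gives the phenol irreversibly, which drains the reversible cycloaddition. The closest known reaction type is the Diels–Alder addition of donor-substituted furans to acetylenic esters and ketones with opening of the 7-oxanorbornadiene to a phenol; not yet shown is the pairing of a 3-alkoxyfuran with an ynone that bears an alkyl group on its β-carbon, a far weaker dienophile than terminal or doubly activated alkynes, hence the excess of diene, the high concentration and the heating. The two bridgehead stereocentres of 13 arise as a racemic pair whose relative configuration is dictated by the bridge, and both disappear on aromatisation, so no stereocontrol is called for. Regioselectivity is needed twice, in the orientation of the partners and in the choice of the C–O bond that breaks, and the one alkoxy group on furan C3 secures both, since it polarises the diene towards C2 and can stabilise a cation only at the distal bridgehead. The allyl cap on the ring A phenol keeps hemiketal formation and oxa-Michael addition away from the ynone during the long heating.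

Step 9
Reactants: 14 1-[3-hydroxy-4-(4-methoxybenzyloxy)-2-prenylphenyl]-3-[2-allyloxy-4-(triisopropylsilyloxy)phenyl]propan-1-one
Product: 15 1-(3,4-dihydroxy-2-prenylphenyl)-3-[2-allyloxy-4-(triisopropylsilyloxy)phenyl]propan-1-one
Conditions: TFA (5 vol %), 1,3,5-trimethoxybenzene (5 equiv), CH2Cl2, 0 °C, short contact; aq NaHCO3
Reagents that add atoms: none
Why: Acidolysis of a 4-methoxybenzyl aryl ether, fast here because the leaving group is a phenol para to a ketone, with the very nucleophilic scavenger taking up the benzyl cation by Friedel–Crafts alkylation before ring A or the prenyl alkene can, and with dilute acid, cold and short contact sparing the ortho-prenylphenol from chroman formation.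

Step 10
Reactants: 15 1-(3,4-dihydroxy-2-prenylphenyl)-3-[2-allyloxy-4-(triisopropylsilyloxy)phenyl]propan-1-one, 16 2-methylbut-3-yn-2-ol
Product: 18 1-[3-hydroxy-4-(2-methylbut-3-yn-2-yloxy)-2-prenylphenyl]-3-[2-allyloxy-4-(triisopropylsilyloxy)phenyl]propan-1-one, via 2-methylbut-3-yn-2-yl trifluoroacetate 17 (not isolated)
Conditions: 16, (CF3CO)2O, DBU, MeCN, 0 °C; then 15, DBU (1.05 equiv), CuCl2·2H2O (1 mol %), MeCN, −5 °C, Ar
Reagents that add atoms: none
Why: Copper-catalysed O-propargylation of a phenol with a tertiary propargylic trifluoroacetate, in which the limiting base ionises only the C4' hydroxyl (para to the ketone, more acidic, unhindered), as in the familiar 4-O-selective alkylation of 3,4-dihydroxyaryl carbonyl compounds, while the prenyl group shields the C3' hydroxyl.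

Step 11
Reactants: 18 1-[3-hydroxy-4-(2-methylbut-3-yn-2-yloxy)-2-prenylphenyl]-3-[2-allyloxy-4-(triisopropylsilyloxy)phenyl]propan-1-one
Product: 19 1-(8-hydroxy-2,2-dimethyl-7-prenyl-2H-chromen-6-yl)-3-[2-allyloxy-4-(triisopropylsilyloxy)phenyl]propan-1-one
Conditions: o-xylene, BHT (cat.), 140 °C, Ar
Reagents that add atoms: none
Why: Aryl propargyl ether Claisen rearrangement to the only free ortho carbon C5', followed by rearomatisation, 1,5-hydrogen shift and oxa-6π electrocyclisation, closes ring D, and the gem-dimethyl acceleration lets it run well below the temperature at which the simple allyl ether on ring A would migrate.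

Step 12
Reactants: 19 1-(8-hydroxy-2,2-dimethyl-7-prenyl-2H-chromen-6-yl)-3-[2-allyloxy-4-(triisopropylsilyloxy)phenyl]propan-1-one
Product: 20 (1R)-1-(8-hydroxy-2,2-dimethyl-7-prenyl-2H-chromen-6-yl)-3-[2-allyloxy-4-(triisopropylsilyloxy)phenyl]propan-1-ol
Conditions: RuCl(p-cymene)[(R,R)-TsDPEN] (2 mol %), HCO2H/Et3N (5:2), EtOAc, 35 °C
Reagents that add atoms: none
Why: Noyori asymmetric transfer hydrogenation of an aryl alkyl ketone, in which the (R,R)-catalyst recognises ring B through a CH/π contact with its cymene ligand and delivers hydride to the Si face, setting C2 as (R), while the outer-sphere mechanism leaves the prenyl, chromene and allyl C=C bonds alone.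

Step 13
Reactants: 20 (1R)-1-(8-hydroxy-2,2-dimethyl-7-prenyl-2H-chromen-6-yl)-3-[2-allyloxy-4-(triisopropylsilyloxy)phenyl]propan-1-ol
Product: 21 (1R)-1-(8-hydroxy-2,2-dimethyl-7-prenyl-2H-chromen-6-yl)-3-[2-hydroxy-4-(triisopropylsilyloxy)phenyl]propan-1-ol
Conditions: Pd(PPh3)4 (5 mol %), morpholine (5 equiv), THF, rt
Reagents that add atoms: none
Why: Tsuji–Trost deallylation, in which zerovalent palladium ionises the aryl allyl ether and morpholine captures the allyl fragment under neutral conditions that disturb neither the benzylic carbinol and its configuration nor the silyl ether or the alkenes.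

Step 14
Reactants: 21 (1R)-1-(8-hydroxy-2,2-dimethyl-7-prenyl-2H-chromen-6-yl)-3-[2-hydroxy-4-(triisopropylsilyloxy)phenyl]propan-1-ol
Product: 22 (2S)-7-O-triisopropylsilylkazinol B
Conditions: PPh3, DIAD, toluene (0.01 M), −20 to 0 °C
Reagents that add atoms: none
Why: Intramolecular Mitsunobu etherification, a 6-exo-tet SN2 displacement of the phosphonium-activated carbinol by the ring A phenol that closes ring C with inversion from (R) to (S), the cold, dilute and non-polar medium disfavouring both ionisation of the electron-rich benzylic centre and intermolecular attack by the hindered C3' hydroxyl.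

Step 15
Reactants: 22 (2S)-7-O-triisopropylsilylkazinol B
Product: 23 kazinol B
Conditions: TBAF, AcOH (1:1), THF, 0 °C
Reagents that add atoms: none
Why: Fluoride-induced cleavage of the aryl silyl ether, buffered with acetic acid so that the phenols never meet a strongly basic medium, and without any effect on C2, the prenyl group or the chromene.

**Compound list**

1 | umbelliferone | O=c1ccc2ccc(O)cc2o1 | starting material
2 | 7-hydroxychroman-2-one | O=C1CCc2ccc(O)cc2O1 | intermediate
3 | 7-(triisopropylsilyloxy)chroman-2-one | O=C1CCc2ccc(O[Si](C(C)C)(C(C)C)C(C)C)cc2O1 | intermediate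
4 | 3-[2-hydroxy-4-(triisopropylsilyloxy)phenyl]-N-methoxy-N-methylpropanamide | CON(C)C(=O)CCc1ccc(O[Si](C(C)C)(C(C)C)C(C)C)cc1O | intermediate
5 | 3-[2-allyloxy-4-(triisopropylsilyloxy)phenyl]-N-methoxy-N-methylpropanamide | CON(C)C(=O)CCc1ccc(O[Si](C(C)C)(C(C)C)C(C)C)cc1OCC=C | intermediate
6 | prenyl bromide | CC(C)=CCBr | starting material
7 | ethynylmagnesium bromide | C#C[Mg]Br | starting material
8 | 5-methylhex-4-en-1-yne | C#CCC=C(C)C | intermediate
9 | lithium 5-methylhex-4-en-1-yn-1-ide | [Li]C#CCC=C(C)C | intermediate
10 | 1-[2-allyloxy-4-(triisopropylsilyloxy)phenyl]-8-methylnon-7-en-4-yn-3-one (prenyl ynone) | CC(C)=CCC#CC(=O)CCc1ccc(O[Si](C(C)C)(C(C)C)C(C)C)cc1OCC=C | intermediate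
11 | 3-bromofuran | Brc1ccoc1 | starting material
12 | 3-(4-methoxybenzyloxy)furan | COc1ccc(COc2ccoc2)cc1 | intermediate
13 | 2-acyl-3-prenyl-5-(4-methoxybenzyloxy)-7-oxabicyclo[2.2.1]hepta-2,5-diene, acyl = 3-[2-allyloxy-4-(triisopropylsilyloxy)phenyl]propanoyl (racemic, one enantiomer drawn) | O1[C@@H]2C(OCc3ccc(OC)cc3)=C[C@H]1C(C(=O)CCc1ccc(O[Si](C(C)C)(C(C)C)C(C)C)cc1OCC=C)=C2CC=C(C)C | intermediate
14 | 1-[3-hydroxy-4-(4-methoxybenzyloxy)-2-prenylphenyl]-3-[2-allyloxy-4-(triisopropylsilyloxy)phenyl]propan-1-one | CC(C)=CCc1c(C(=O)CCc2ccc(O[Si](C(C)C)(C(C)C)C(C)C)cc2OCC=C)ccc(OCc2ccc(OC)cc2)c1O | intermediate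
15 | 1-(3,4-dihydroxy-2-prenylphenyl)-3-[2-allyloxy-4-(triisopropylsilyloxy)phenyl]propan-1-one | CC(C)=CCc1c(C(=O)CCc2ccc(O[Si](C(C)C)(C(C)C)C(C)C)cc2OCC=C)ccc(O)c1O | intermediate
16 | 2-methylbut-3-yn-2-ol | CC(C)(O)C#C | starting material
17 | 2-methylbut-3-yn-2-yl trifluoroacetate | CC(C)(C#C)OC(=O)C(F)(F)F | intermediate
18 | 1-[3-hydroxy-4-(2-methylbut-3-yn-2-yloxy)-2-prenylphenyl]-3-[2-allyloxy-4-(triisopropylsilyloxy)phenyl]propan-1-one | CC(C)=CCc1c(C(=O)CCc2ccc(O[Si](C(C)C)(C(C)C)C(C)C)cc2OCC=C)ccc(OC(C)(C)C#C)c1O | intermediate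
19 | 1-(8-hydroxy-2,2-dimethyl-7-prenyl-2H-chromen-6-yl)-3-[2-allyloxy-4-(triisopropylsilyloxy)phenyl]propan-1-one | CC(C)=CCc1c(C(=O)CCc2ccc(O[Si](C(C)C)(C(C)C)C(C)C)cc2OCC=C)cc2c(c1O)OC(C)(C)C=C2 | intermediate
20 | (1R)-1-(8-hydroxy-2,2-dimethyl-7-prenyl-2H-chromen-6-yl)-3-[2-allyloxy-4-(triisopropylsilyloxy)phenyl]propan-1-ol | CC(C)=CCc1c([C@H](O)CCc2ccc(O[Si](C(C)C)(C(C)C)C(C)C)cc2OCC=C)cc2c(c1O)OC(C)(C)C=C2 | intermediate
21 | (1R)-1-(8-hydroxy-2,2-dimethyl-7-prenyl-2H-chromen-6-yl)-3-[2-hydroxy-4-(triisopropylsilyloxy)phenyl]propan-1-ol | CC(C)=CCc1c([C@H](O)CCc2ccc(O[Si](C(C)C)(C(C)C)C(C)C)cc2O)cc2c(c1O)OC(C)(C)C=C2 | intermediate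
22 | (2S)-7-O-triisopropylsilylkazinol B | CC(C)=CCc1c([C@@H]2CCc3ccc(O[Si](C(C)C)(C(C)C)C(C)C)cc3O2)cc2c(c1O)OC(C)(C)C=C2 | intermediate
23 | kazinol B, (2S) | CC(C)=CCc1c([C@@H]2CCc3ccc(O)cc3O2)cc2c(c1O)OC(C)(C)C=C2 | target

**Step count**

Total step count: 15.
Longest linear sequence: 13 steps (steps 1–4, 6, 8–15, from umbelliferone).

**Steps most likely to fail**

**Step 8.**
- **Risk:** the internal ynone may add too slowly. Cycloreversion, thermal drift of the skipped enyne into conjugation, or open-chain conjugate addition at furan C2 without ring closure could then win, and the orientation of the partners could erode.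
- **Fallback:** it sets out from Weinreb amide 5, uses 17 made from 16 as in step 10, and comes back at 14. Ring B is taken from an arene instead of being built.
- Commercial 5-bromosalicylaldehyde is alkylated with 4-methoxybenzyl chloride (K2CO3, DMF) to 5-bromo-2-(4-methoxybenzyloxy)benzaldehyde F1.
- Baeyer–Villiger oxidation (mCPBA, CH2Cl2) gives 5-bromo-2-(4-methoxybenzyloxy)phenyl formate F2, and methanolysis (K2CO3, MeOH) gives 5-bromo-2-(4-methoxybenzyloxy)phenol F3.
- Alkylation with 17 (CuCl2·2H2O, DBU, MeCN) gives the 1,1-dimethylpropargyl ether F4. Semihydrogenation (H2, Pd/CaCO3 poisoned with Pb(OAc)2, quinoline) then gives the 1,1-dimethylallyl ether F5.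
- An aromatic Claisen rearrangement (toluene, 110 °C) moves the allyl unit with transposition to the only free ortho carbon, giving 3-bromo-6-(4-methoxybenzyloxy)-2-prenylphenol F6.
- Two equivalents of n-BuLi (THF, −78 °C) convert this into the lithium phenoxide aryllithium F7, which is acylated by 5 to give 14.

**Step 14.**
- **Risk:** the activated benzylic carbinol, para to the planar chromene oxygen, may partly ionise. That would erode configurational purity and open the way to elimination.
- **Fallback:** it sets out from 18 and comes back at 22, closing ring C before ring D. In the propargyl ether the bulky tertiary alkyl group, wedged against the C3' hydroxyl, turns the C4' oxygen out of conjugation. Ring B therefore supports a benzylic cation less well than the chromene does.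
- Ketone 18 is reduced as in step 12 to the (R)-carbinol propargyl ether F8 and deallylated as in step 13 to the phenol carbinol F9. The allyl aryl ether should ionise far more readily than the tertiary propargyl aryl ether.
- Mitsunobu cyclisation as in step 14 gives the (2S)-flavan propargyl ether F10, and heating as in step 11 then builds ring D on the finished flavan to give 22.

**Step 6.**
- **Risk:** base may move the skipped enyne into a conjugated allenyl or dienyl ketone, and the released hydroxylamine may add to the ynone in conjugate fashion while the tetrahedral adduct collapses.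
- **Fallback:** it sets out from 5 and comes back at 10. The ketone is reached by oxidation instead of acylation, so it first appears in a neutral, amine-free medium.
- DIBAL-H (toluene, −78 °C) reduces 5 to 3-[2-allyloxy-4-(triisopropylsilyloxy)phenyl]propanal F11.
- Addition of 9 (THF, −78 °C) gives the racemic propargylic alcohol F12, and activated MnO2 (CH2Cl2, rt) oxidises it to 10.

Further compounds
F1 | step 8 | 5-bromo-2-(4-methoxybenzyloxy)benzaldehyde | COc1ccc(COc2ccc(Br)cc2C=O)cc1
F2 | step 8 | 5-bromo-2-(4-methoxybenzyloxy)phenyl formate | COc1ccc(COc2ccc(Br)cc2OC=O)cc1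
F3 | step 8 | 5-bromo-2-(4-methoxybenzyloxy)phenol | COc1ccc(COc2ccc(Br)cc2O)cc1
F4 | step 8 | 4-bromo-1-(4-methoxybenzyloxy)-2-(2-methylbut-3-yn-2-yloxy)benzene | COc1ccc(COc2ccc(Br)cc2OC(C)(C)C#C)cc1
F5 | step 8 | 4-bromo-1-(4-methoxybenzyloxy)-2-(2-methylbut-3-en-2-yloxy)benzene | COc1ccc(COc2ccc(Br)cc2OC(C)(C)C=C)cc1
F6 | step 8 | 3-bromo-6-(4-methoxybenzyloxy)-2-prenylphenol | CC(C)=CCc1c(Br)ccc(OCc2ccc(OC)cc2)c1O
F7 | step 8 | lithium 3-lithio-6-(4-methoxybenzyloxy)-2-prenylphenoxide | [Li]Oc1c(CC=C(C)C)c([Li])ccc1OCc1ccc(OC)cc1
F8 | step 14 | (1R)-3-[2-allyloxy-4-(triisopropylsilyloxy)phenyl]-1-[3-hydroxy-4-(2-methylbut-3-yn-2-yloxy)-2-prenylphenyl]propan-1-ol | CC(C)=CCc1c([C@H](O)CCc2ccc(O[Si](C(C)C)(C(C)C)C(C)C)cc2OCC=C)ccc(OC(C)(C)C#C)c1O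
F9 | step 14 | (1R)-3-[2-hydroxy-4-(triisopropylsilyloxy)phenyl]-1-[3-hydroxy-4-(2-methylbut-3-yn-2-yloxy)-2-prenylphenyl]propan-1-ol | CC(C)=CCc1c([C@H](O)CCc2ccc(O[Si](C(C)C)(C(C)C)C(C)C)cc2O)ccc(OC(C)(C)C#C)c1O
F10 | step 14 | (2S)-2-[3-hydroxy-4-(2-methylbut-3-yn-2-yloxy)-2-prenylphenyl]-7-(triisopropylsilyloxy)chroman | CC(C)=CCc1c([C@@H]2CCc3ccc(O[Si](C(C)C)(C(C)C)C(C)C)cc3O2)ccc(OC(C)(C)C#C)c1O
F11 | step 6 | 3-[2-allyloxy-4-(triisopropylsilyloxy)phenyl]propanal | O=CCCc1ccc(O[Si](C(C)C)(C(C)C)C(C)C)cc1OCC=C
F12 | step 6 | 1-[2-allyloxy-4-(triisopropylsilyloxy)phenyl]-8-methylnon-7-en-4-yn-3-ol (racemic) | CC(C)=CCC#CC(O)CCc1ccc(O[Si](C(C)C)(C(C)C)C(C)C)cc1OCC=C
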